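## Structural features

The target 15, 4,6-dibromo-2-(3,5-dibromo-2-methoxyphenoxy)-3-methoxyphenol, is made of two benzene rings joined by a single ether oxygen; it has no further ring, no chain beyond two O-methyl groups and no stereocentre. Ring A is numbered from its ether carbon C1 and carries OMe at C2 and bromine at C3 and C5; ring B is numbered from its ether carbon C1' and carries the free OH at C2', bromine at C3' and C5' and OMe at C6'. Three of the four carbons ortho to the ether oxygen are oxygenated (C2, C2', C6'), so the diaryl ether is crowded and electron-rich on both sides, a poor case for a late copper- or palladium-mediated C–O coupling. The sensitive groups are the four aryl bromides, which rule out hydrogenolysis, halogen–metal exchange and zerovalent palladium late in the route, and the free phenol of ring B, which is open to oxidation. The difficulty lies less in the carbon skeleton than in bookkeeping: three oxygen substituents of two kinds (one OH, two OMe) must end up on the right carbons of two rings, and four bromines must occupy exactly C3, C5, C3' and C5'. Ring B's bromines lie ortho and para to its two flanking oxygens and can be left to electrophilic substitution. Ring A is where the key step intervenes: its row C1(OAr)–C2(O)–C3 corresponds to C4–C3–C2 of a 4-aryloxyacetoacetate, whose ester carbon marks C3 for later exchange against bromine, and its row C4–C5(Br)–C6 corresponds to bromomalonaldehyde, so ring A can be assembled from these two pieces with the C2 oxygen emerging as the only free OH of the molecule.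

## Logic of the disconnections

15 to 14: the O–CH2Ph bond on the C2' oxygen is cut. A benzyl group on this oxygen is what keeps it apart from the ring A oxygen until the latter has been methylated. The forward step must free the phenol without reducing any of four C–Br bonds and without touching either methyl ether, which points to a Lewis acid and away from hydrogen.

14 to 13: the O–CH3 bond at C2 of ring A is cut. 13 has exactly one free OH, so the methylation needs no selectivity; the only demand is that a hindered, rather acidic phenol be alkylated.

13 to 12: three C–Br bonds are cut, C3–Br of ring A (traced back to a C–CO2H bond) and C3'–Br and C5'–Br of ring B. The carboxyl of 12 stands exactly where the last ring A bromine belongs and is ortho to the free OH, so it can be replaced at the same carbon. The two ring B positions are each activated by two alkoxy groups. Three bromines arrive in one operation, and ring A's pattern is fixed by construction and not by directing effects. The forward step must spare the benzyl ether and stop short of a further bromination.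

12 to 11: the ester C–O bond is cut; the free carboxylate is needed for the ipso substitution, and the forward step is a plain hydrolysis.

11 to 8 and 10: ring A bonds C1–C6 and C3–C4 are cut. The ring falls into a four-carbon bis-nucleophile that already carries the diaryl ether oxygen, the future C2 oxygen and the ester placeholder, and a three-carbon bis-electrophile that carries the C5 bromine. The crowded aryl–O–aryl linkage is therefore never forged at an aromatic carbon. The forward step must engage carbon (not oxygen) of 8, terminus first and centre second, under a Lewis acid that the benzyl ether tolerates.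

8 to 7 to 6: two O–Si bonds are cut in turn, so that 8 is seen as the masked dianion of 6. The forward steps call for enol silylation, then deprotonation at the aryloxy-bearing carbon and O-silylation, with strict exclusion of water.

10 to 9: one O–Si bond is cut; silylation makes the enol form of 9 soluble and compatible with the Lewis acid.

6 to 4 and 5: the ArO–CH2 bond is cut. The hindered phenoxide attacks an sp3 carbon next to a ketone, the easiest kind of ether formation. The forward step must keep 5 from condensing with itself.

4 to 2 to 1: the C1'–O bond is traced back through 3 to a formyl group (aldehyde to phenol by peracid oxidation and formate cleavage), and the O–benzyl bond is cut. 1 already has the two flanking oxygens in different forms, one OMe and one free OH, so ring B's oxygens are told apart from the first step.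

## Other disconnections considered

Alternative 1: The cut is at the two flanking C–O bonds of ring B (C2'–O and C6'–O), which leads back to the dialdehyde 2-(3,5-dibromo-2-methoxyphenoxy)benzene-1,3-dicarbaldehyde A1. In the forward key step, 3-chloroperoxybenzoic acid followed by K2CO3 in methanol would convert both formyl groups of A1 into hydroxyls with aryl migration, giving 2-(3,5-dibromo-2-methoxyphenoxy)benzene-1,3-diol A2.
In its favour: A1 should come from 3,5-dibromo-2-methoxyphenol A3 and 2-fluorobenzene-1,3-dicarbaldehyde A4 by nucleophilic aromatic substitution, because the fluoride of A4 is activated by two ortho formyl groups. The hindered ether is thus made under the mildest conditions, and A3 brings ring A with both bromines and its methoxy group already fixed.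
Against it: A2 has two equivalent hydroxyls while the target needs one OH and one OMe. Monomethylation of A2 to 2-(3,5-dibromo-2-methoxyphenoxy)-3-methoxyphenol A5 is a statistical desymmetrisation, and only then can A5 be dibrominated on ring B to finish.
Structure: for ring A this plan is the equal or the better of the chosen one, since no placeholder has to be exchanged. For ring B it is weaker, because the chosen plan carries the two oxygens in different forms from compound 1 onward.
Mechanism: substitution at the activated fluoride of A4 and Baeyer–Villiger chemistry on A1 need no moisture-sensitive intermediate, an advantage over the silyl diene chemistry.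
Step economy: it is shorter (about five to six operations against eleven), but the saving is partly consumed by the unselective methylation. The ring B bromination is common to both plans.

Alternative 2: The cut is the C1'–C2' bond of a ring B that is not yet aromatic. In the forward key step, KOtBu would close methyl 6-(3,5-dibromo-2-methoxyphenoxy)-5-oxohexanoate A6 by intramolecular Claisen condensation to 2-(3,5-dibromo-2-methoxyphenoxy)cyclohexane-1,3-dione A7. A6 would come from A3 and methyl 6-bromo-5-oxohexanoate A8 by O-alkylation.
In its favour: in A6 only the aryloxy-bearing carbon can reach the ester through a six-membered transition state, so the closure to A7 is regiochemically unambiguous. A 1,3-dione such as A7 can be converted into its mono enol methyl ether, so an oxidative aromatisation (for example iodine in methanol) could lead to A5 with the OH/OMe distinction built in and no protecting group. Dibromination of A5 would then finish the synthesis.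
Against it: the aromatisation of A7 must be oxidative yet spare two aryl bromides, which excludes palladium dehydrogenation. Halogenation–elimination sequences on so electron-rich a product risk uncontrolled ring halogenation, and A8 is a labile, lachrymatory bromo ketone.
Structure: both plans build one ring from acyclic material, but the chosen plan builds ring A, the ring whose bromine pattern profits from construction.
Mechanism: the chosen key step delivers the arene directly at the right oxidation level, whereas this plan needs a separate and uncertain dehydrogenation.
Step economy and protecting groups: this plan is the better one on paper, being shorter and free of the benzyl group and its removal.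

Alternative 3: All four C–Br bonds are cut. In the forward key step, four equivalents of bromine in buffered acetic acid would substitute 2-[2-(benzyloxy)-6-methoxyphenoxy]phenol A9 at C3 and C5 of both rings to give 2-[2-(benzyloxy)-3,5-dibromo-6-methoxyphenoxy]-4,6-dibromophenol A10, which has the same constitution as compound 13. A9 should be available from compound 4 and 2-fluorobenzaldehyde A11 by nucleophilic aromatic substitution, the fluoride of A11 being activated by its ortho formyl group. This gives 2-[2-(benzyloxy)-6-methoxyphenoxy]benzaldehyde A12, and peracid oxidation of the formyl group of A12 with formate cleavage leads to A9.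
In its favour: every bromine of the target lies ortho or para to an oxygen that directs it, so innate electrophilic selectivity matches the target on both rings. After A10 the route would end with the same methylation and debenzylation as the chosen plan.
Against it: four substitutions must all go to completion in one flask without a fifth (para to the ether oxygen on either ring), and mixtures of tri-, tetra- and pentabromides would be hard to separate. The peracid step on A12 relies on a migrating ring with a single ortho aryloxy donor.
Structure: the chosen plan fixes both ring A bromines by construction (C5 from the three-carbon unit, C3 by replacement of the carboxyl), whereas this plan trusts directing effects. For ring B the two plans are equal, since both use the same substitution.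
Mechanism: this plan uses only robust textbook steps, from A11 to A10, and is the better one on that count.
Step economy: it is clearly better, about seven steps against eleven. The chosen plan pays roughly four steps for positional certainty on ring A.

Key step: step 7

Remark on the chemistry: the double-bond geometries of 7, 8 and 10 are assumed to be uncontrolled and immaterial, because all of these double bonds are consumed when ring A aromatises; one isomer of each is drawn.

## Route

Step 1
Reactants: 1 2-hydroxy-6-methoxybenzaldehyde
Product: 2 2-(benzyloxy)-6-methoxybenzaldehyde
Conditions: BnBr, K2CO3, DMF, 60 °C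
Reagents that add atoms: benzyl bromide, BrCc1ccccc1
Why: Williamson ether synthesis on a phenoxide; the benzyl group marks the oxygen that becomes the free OH of ring B.

Step 2
Reactants: 2 2-(benzyloxy)-6-methoxybenzaldehyde
Product: 4 2-(benzyloxy)-6-methoxyphenol, via aryl formate 3 (not isolated)
Conditions: mCPBA, CH2Cl2, 0 → 20 °C; then K2CO3 (cat.), MeOH, 20 °C
Reagents that add atoms: 3-chloroperoxybenzoic acid, OOC(=O)c1cccc(Cl)c1
Why: Baeyer–Villiger (Dakin-type) oxidation; the aryl group, made electron-rich by two ortho alkoxy groups, migrates in preference to hydrogen, and methanolysis of the formate releases the phenol.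

Step 3
Reactants: 4 2-(benzyloxy)-6-methoxyphenol; 5 methyl 4-chloro-3-oxobutanoate
Product: 6 methyl 4-[2-(benzyloxy)-6-methoxyphenoxy]-3-oxobutanoate
Conditions: NaH (2.2 equiv), THF, 0 °C; then 5, 0 → 20 °C; aq. HCl
Reagents that add atoms: none
Why: SN2 displacement of the primary chloride next to the ketone by the phenoxide; the second equivalent of base holds the acetoacetate as its enolate, so that the phenoxide is not quenched and C2 is not alkylated.

Step 4
Reactants: 6 methyl 4-[2-(benzyloxy)-6-methoxyphenoxy]-3-oxobutanoate
Product: 7 methyl (2E)-4-[2-(benzyloxy)-6-methoxyphenoxy]-3-(trimethylsilyloxy)but-2-enoate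
Conditions: Me3SiCl, Et3N, toluene, 20 °C
Reagents that add atoms: chlorotrimethylsilane, C[Si](C)(C)Cl
Why: O-silylation of the enol of a beta-keto ester under amine base, the standard first stage in the preparation of 1,3-bis(silyloxy)dienes.

Step 5
Reactants: 7 methyl (2E)-4-[2-(benzyloxy)-6-methoxyphenoxy]-3-(trimethylsilyloxy)but-2-enoate
Product: 8 (1Z,3Z)-4-[2-(benzyloxy)-6-methoxyphenoxy]-1-methoxy-1,3-bis(trimethylsilyloxy)buta-1,3-diene
Conditions: lithium diisopropylamide, THF, −78 °C; then Me3SiCl, −78 → 20 °C
Reagents that add atoms: chlorotrimethylsilane, C[Si](C)(C)Cl
Why: Kinetic gamma-deprotonation of the silyloxy enoate at the aryloxy-bearing carbon and O-silylation of the resulting ester dienolate give the bis(silyloxy)diene, a masked acetoacetate dianion; it is used without chromatography.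

Step 6
Reactants: 9 bromomalonaldehyde
Product: 10 (2Z)-2-bromo-3-(trimethylsilyloxy)prop-2-enal
Conditions: Me3SiCl, Et3N, CH2Cl2, 0 → 20 °C
Reagents that add atoms: chlorotrimethylsilane, C[Si](C)(C)Cl
Why: O-silylation of the strongly enolised dialdehyde; the product is filtered from the ammonium salt under argon and used at once.

Step 7
Reactants: 8 (1Z,3Z)-4-[2-(benzyloxy)-6-methoxyphenoxy]-1-methoxy-1,3-bis(trimethylsilyloxy)buta-1,3-diene; 10 (2Z)-2-bromo-3-(trimethylsilyloxy)prop-2-enal
Product: 11 methyl 3-[2-(benzyloxy)-6-methoxyphenoxy]-5-bromo-2-hydroxybenzoate
Conditions: TiCl4 (1.1 equiv), CH2Cl2, −78 → 20 °C; then aq. HCl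
Reagents that add atoms: none
Why: TiCl4 binds the aldehyde oxygen of 10, and the terminal, aryloxy-bearing carbon of 8 (the gamma-carbon of the masked dianion and its most nucleophilic site) adds to an aldehyde-level carbon of 10 in a vinylogous Mukaiyama aldol step that forms ring A bond C1–C6. The remaining silyl enol ether carbon, the central ester-bearing one, then attacks the second aldehyde-level carbon of the three-carbon unit and forms bond C3–C4. This ring closure is a 6-exo-trig intramolecular aldol-type addition of an enol silyl ether to a carbonyl-level carbon, an allowed mode for a six-membered ring. Loss of silanol and water from the cyclised adduct aromatises ring A to the salicylate, driven by aromaticity and by the hydrogen bond between the new OH and the ester. The closest known reaction type is the Lewis-acid-mediated formal [3+3] cyclocondensation of 1,3-bis(silyloxy)-1,3-dienes, 4-aryloxy dienes included, with 3-silyloxy enones, enals and malonaldehyde equivalents. No stereocentre is formed. The step needs attack through carbon and in the order terminus then centre, both inherent in the diene, and because the two ends of 10 are equivalent at the aldehyde level either orientation gives the same constitution. One equivalent of TiCl4 at low temperature is chosen so that the benzyl ether, which keeps the ring B oxygen distinct from the new free OH, survives.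

Step 8
Reactants: 11 methyl 3-[2-(benzyloxy)-6-methoxyphenoxy]-5-bromo-2-hydroxybenzoate
Product: 12 3-[2-(benzyloxy)-6-methoxyphenoxy]-5-bromo-2-hydroxybenzoic acid
Conditions: LiOH, THF/MeOH/H2O, 60 °C; then aq. HCl
Reagents that add atoms: lithium hydroxide, [Li+].[OH-]
Why: Ester saponification; excess hydroxide and warming overcome the lower electrophilicity of the salicylate dianion, and no other group is base-sensitive.

Step 9
Reactants: 12 3-[2-(benzyloxy)-6-methoxyphenoxy]-5-bromo-2-hydroxybenzoic acid
Product: 13 2-[2-(benzyloxy)-3,5-dibromo-6-methoxyphenoxy]-4,6-dibromophenol
Conditions: Br2 (3.1 equiv), NaOAc, AcOH/H2O, 20 → 40 °C, dark; then aq. Na2S2O3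
Reagents that add atoms: bromine, BrBr
Why: Threefold electrophilic bromination: ring B reacts at C3' and C5', each ortho to one alkoxy group and para to the other, while on ring A the only carbon ortho or para to the free OH that can still react is the carboxyl-bearing one, where ipso attack and loss of CO2 (bromodecarboxylation of a salicylic acid) install the C3 bromine. The acetate buffer keeps the acid as its carboxylate, which favours the ipso step, and removes HBr, which protects the benzyl ether.

Step 10
Reactants: 13 2-[2-(benzyloxy)-3,5-dibromo-6-methoxyphenoxy]-4,6-dibromophenol
Product: 14 1-(benzyloxy)-4,6-dibromo-2-(3,5-dibromo-2-methoxyphenoxy)-3-methoxybenzene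
Conditions: MeI, K2CO3, DMF, 40 °C
Reagents that add atoms: iodomethane, CI
Why: Williamson methylation of the only free phenol; a small electrophile in a dipolar aprotic solvent copes with the two ortho substituents.

Step 11
Reactants: 14 1-(benzyloxy)-4,6-dibromo-2-(3,5-dibromo-2-methoxyphenoxy)-3-methoxybenzene
Product: 15 4,6-dibromo-2-(3,5-dibromo-2-methoxyphenoxy)-3-methoxyphenol
Conditions: BCl3, C6HMe5, CH2Cl2, −78 °C; then MeOH
Reagents that add atoms: none
Why: Lewis-acid cleavage of an aryl benzyl ether with transfer of the benzyl cation to pentamethylbenzene (Friedel–Crafts trapping); no reducing agent meets the four C–Br bonds, and at −78 °C the aryl methyl ethers should not be attacked.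

## Compound list

1 | 2-hydroxy-6-methoxybenzaldehyde | COc1cccc(O)c1C=O | starting material
2 | 2-(benzyloxy)-6-methoxybenzaldehyde | COc1cccc(OCc2ccccc2)c1C=O | intermediate
3 | 2-(benzyloxy)-6-methoxyphenyl formate | COc1cccc(OCc2ccccc2)c1OC=O | intermediate
4 | 2-(benzyloxy)-6-methoxyphenol | COc1cccc(OCc2ccccc2)c1O | intermediate
5 | methyl 4-chloro-3-oxobutanoate (methyl 4-chloroacetoacetate) | COC(=O)CC(=O)CCl | starting material
6 | methyl 4-[2-(benzyloxy)-6-methoxyphenoxy]-3-oxobutanoate | COC(=O)CC(=O)COc1c(OC)cccc1OCc1ccccc1 | intermediate
7 | methyl (2E)-4-[2-(benzyloxy)-6-methoxyphenoxy]-3-(trimethylsilyloxy)but-2-enoate | COC(=O)/C=C(/O[Si](C)(C)C)COc1c(OC)cccc1OCc1ccccc1 | intermediate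
8 | (1Z,3Z)-4-[2-(benzyloxy)-6-methoxyphenoxy]-1-methoxy-1,3-bis(trimethylsilyloxy)buta-1,3-diene | CO/C(O[Si](C)(C)C)=C/C(O[Si](C)(C)C)=C/Oc1c(OC)cccc1OCc1ccccc1 | intermediate
9 | bromomalonaldehyde (2-bromopropanedial) | O=CC(Br)C=O | starting material
10 | (2Z)-2-bromo-3-(trimethylsilyloxy)prop-2-enal | O=C/C(Br)=C/O[Si](C)(C)C | intermediate
11 | methyl 3-[2-(benzyloxy)-6-methoxyphenoxy]-5-bromo-2-hydroxybenzoate | COC(=O)c1cc(Br)cc(Oc2c(OC)cccc2OCc2ccccc2)c1O | intermediate
12 | 3-[2-(benzyloxy)-6-methoxyphenoxy]-5-bromo-2-hydroxybenzoic acid | OC(=O)c1cc(Br)cc(Oc2c(OC)cccc2OCc2ccccc2)c1O | intermediate
13 | 2-[2-(benzyloxy)-3,5-dibromo-6-methoxyphenoxy]-4,6-dibromophenol | Oc1c(Br)cc(Br)cc1Oc1c(OC)c(Br)cc(Br)c1OCc1ccccc1 | intermediate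
14 | 1-(benzyloxy)-4,6-dibromo-2-(3,5-dibromo-2-methoxyphenoxy)-3-methoxybenzene | COc1c(Br)cc(Br)cc1Oc1c(OCc2ccccc2)c(Br)cc(Br)c1OC | intermediate
15 | 4,6-dibromo-2-(3,5-dibromo-2-methoxyphenoxy)-3-methoxyphenol | COc1c(Br)cc(Br)cc1Oc1c(O)c(Br)cc(Br)c1OC | target

## Step count and least certain steps

Total step count: 11. Longest linear sequence: 10 steps (steps 1 to 5 and 7 to 11); step 6 is a one-step side branch.

Step 7 (key step). The most likely failures are loss of the benzyl group under the stoichiometric Lewis acid and hydrolysis or oligomerisation of the sensitive bromo silyloxy enal before the second C–C bond forms. Protodesilylation of the diene back to the keto ester is also possible. The fallback sets out from 8 and returns at 13; it changes the three-carbon partner and moves the C5 bromine to a later electrophilic step. Compound 8 would be condensed with 1,1,3,3-tetramethoxypropane under catalytic Me3SiOTf (CH2Cl2, −78 → 20 °C), a stable bis-acetal that needs no stoichiometric metal halide, which should give methyl 3-[2-(benzyloxy)-6-methoxyphenoxy]-2-hydroxybenzoate F1. Saponification of F1 with LiOH would give 3-[2-(benzyloxy)-6-methoxyphenoxy]-2-hydroxybenzoic acid F2. Bromine (4.1 equiv) in NaOAc-buffered aqueous acetic acid should then brominate ring A of F2 para to the OH, replace the carboxyl group ipso and dibrominate ring B, arriving at 13.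

Step 9. The ipso substitution may lag behind the ring B bromination, so that carboxyl-bearing material persists while excess bromine begins to attack a fifth position. If the buffer is exhausted, HBr may erode the benzyl ether. The fallback sets out from 12 and returns at 13; it installs the C3 bromine on a C–H bond instead. Protodecarboxylation of 12 (Ag2CO3 cat., AcOH, DMSO, 120 °C) should give 2-[2-(benzyloxy)-6-methoxyphenoxy]-4-bromophenol F3. Bromine (3 equiv, NaOAc, AcOH) should then substitute the one free position ortho to the OH of ring A of F3 together with C3' and C5' of ring B, giving 13.

Step 3. Under base the chloro keto ester may condense with itself (enolate alkylation by the CH2Cl group of a second molecule) faster than the hindered phenoxide is O-alkylated. The fallback sets out from 4 and returns at 6; it builds the keto ester by C–C instead of C–O bond formation. Alkylation of 4 with methyl bromoacetate (K2CO3, acetone) would give methyl [2-(benzyloxy)-6-methoxyphenoxy]acetate F4. Crossed Claisen condensation of F4 with an excess of the lithium enolate of methyl acetate (lithium diisopropylamide, MeOAc, THF, −78 °C) would then give 6.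

Step 5. Deprotonation at the aryloxy-bearing carbon may be incomplete, silylation may occur partly at carbon, and the diene may lose silyl groups by adventitious hydrolysis during isolation. The fallback sets out from 6 and returns at 8; it avoids the carbanion altogether. Soft enolisation of 6 with Me3SiOTf (2.2 equiv) and Et3N in Et2O at 0 °C should silylate both enolisable positions in one operation, with 7 skipped. No compound outside the compound list is formed (F0).

## Further compounds

F1 | step 7 | methyl 3-[2-(benzyloxy)-6-methoxyphenoxy]-2-hydroxybenzoate | COC(=O)c1cccc(Oc2c(OC)cccc2OCc2ccccc2)c1O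
F2 | step 7 | 3-[2-(benzyloxy)-6-methoxyphenoxy]-2-hydroxybenzoic acid | OC(=O)c1cccc(Oc2c(OC)cccc2OCc2ccccc2)c1O
F3 | step 9 | 2-[2-(benzyloxy)-6-methoxyphenoxy]-4-bromophenol | Oc1ccc(Br)cc1Oc1c(OC)cccc1OCc1ccccc1
F4 | step 3 | methyl [2-(benzyloxy)-6-methoxyphenoxy]acetate | COC(=O)COc1c(OC)cccc1OCc1ccccc1
F0 | step 5 | none | none
A1 | alternative 1 | 2-(3,5-dibromo-2-methoxyphenoxy)benzene-1,3-dicarbaldehyde | COc1c(Br)cc(Br)cc1Oc1c(C=O)cccc1C=O
A2 | alternative 1 | 2-(3,5-dibromo-2-methoxyphenoxy)benzene-1,3-diol | COc1c(Br)cc(Br)cc1Oc1c(O)cccc1O
A3 | alternative 1 | 3,5-dibromo-2-methoxyphenol | COc1c(O)cc(Br)cc1Br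
A4 | alternative 1 | 2-fluorobenzene-1,3-dicarbaldehyde | O=Cc1cccc(C=O)c1F
A5 | alternative 1 | 2-(3,5-dibromo-2-methoxyphenoxy)-3-methoxyphenol | COc1cccc(O)c1Oc1cc(Br)cc(Br)c1OC
A6 | alternative 2 | methyl 6-(3,5-dibromo-2-methoxyphenoxy)-5-oxohexanoate | COC(=O)CCCC(=O)COc1cc(Br)cc(Br)c1OC
A7 | alternative 2 | 2-(3,5-dibromo-2-methoxyphenoxy)cyclohexane-1,3-dione | COc1c(Br)cc(Br)cc1OC1C(=O)CCCC1=O
A8 | alternative 2 | methyl 6-bromo-5-oxohexanoate | COC(=O)CCCC(=O)CBr
A9 | alternative 3 | 2-[2-(benzyloxy)-6-methoxyphenoxy]phenol | Oc1ccccc1Oc1c(OC)cccc1OCc1ccccc1
A10 | alternative 3 | 2-[2-(benzyloxy)-3,5-dibromo-6-methoxyphenoxy]-4,6-dibromophenol | Oc1c(Br)cc(Br)cc1Oc1c(OC)c(Br)cc(Br)c1OCc1ccccc1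
A11 | alternative 3 | 2-fluorobenzaldehyde | O=Cc1ccccc1F
A12 | alternative 3 | 2-[2-(benzyloxy)-6-methoxyphenoxy]benzaldehyde | O=Cc1ccccc1Oc1c(OC)cccc1OCc1ccccc1
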